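**Retrosynthetic overview**

1. The target comes from a fully silylated bis-benzodioxane enoate by ester reduction and fluoride desilylation. Ring D (the dioxane fused to ring A, the propenol-bearing arene) is closed by Pd-catalysed aryl C–O coupling of an Evans syn glycolate aldol adduct between a ring E aldehyde and a ring A aryloxyacetyl imide. One borohydride step removes both auxiliaries and delivers both CH2OH groups.
2. Ring E (the dioxane fused to the central arene, ring B) is closed through its C–C bond: DDQ abstracts hydride from an ArO–CH2–aryl ether, and the titanium enolate of the ArO–CH2–C(=O)N imide on the neighbouring oxygen captures the cation.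
3. Enabling feature: the two sp3 carbons of ring E each hang on one of the two ortho oxygens of ring B. One is an O–CH benzylic to the electron-rich catechol ring C (hydride-labile). The other is an O–CH next to the CH2OH carbon (enolisable when that carbon is at the acyl level). Loss of H− from the first and H+ from the second leaves a cation and an enolate tethered for six-membered closure.
4. The bis-ether precursor comes from 3,4-dihydroxybenzaldehyde (used twice, as ring B and ring C) and (R)-4-benzyl-3-(bromoacetyl)oxazolidin-2-one. The ring A imide comes from 3-bromo-4-hydroxybenzaldehyde (Wittig) and the (S)-bromoacetyl imide.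
5. Ring order: ring E (C–C closure) first, ring D (C–O closure) second; rings A, B and C are bought aromatic.

Key step: step 7

Remark on the chemistry: the closure in step 7 is assumed to give the trans ring under kinetic control; a minor cis isomer would be removed by chromatography of the imide.

**Step 1**
Reactants: 1 3,4-dihydroxybenzaldehyde
Product: 2 3,4-bis(triisopropylsilyloxy)benzaldehyde
Conditions: TIPSCl (2.4 equiv), imidazole, DMF, rt
Reagents that add atoms: triisopropylsilyl chloride, CC(C)[Si](Cl)(C(C)C)C(C)C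
Why: Silylation of both phenols; the bulky silyl ethers keep ring C electron-rich for the later hydride abstraction and are removable by fluoride at the end.

**Step 2**
Reactants: 2 3,4-bis(triisopropylsilyloxy)benzaldehyde
Product: 3 [3,4-bis(triisopropylsilyloxy)phenyl]methanol
Conditions: NaBH4, THF/EtOH, 0 °C
Reagents that add atoms: none
Why: Borohydride reduction of the aryl aldehyde to the benzylic alcohol; no stereocenter is formed.

**Step 3**
Reactants: 3 [3,4-bis(triisopropylsilyloxy)phenyl]methanol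
Product: 4 4-(bromomethyl)-1,2-bis(triisopropylsilyloxy)benzene
Conditions: CBr4, PPh3, CH2Cl2, 0 °C; used without storage
Reagents that add atoms: carbon tetrabromide, BrC(Br)(Br)Br
Why: The Appel reaction converts the benzylic alcohol into the bromide under neutral conditions that spare the aryl silyl ethers.

**Step 4**
Reactants: 1 3,4-dihydroxybenzaldehyde; 4 4-(bromomethyl)-1,2-bis(triisopropylsilyloxy)benzene
Product: 5 4-{[3,4-bis(triisopropylsilyloxy)phenyl]methoxy}-3-hydroxybenzaldehyde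
Conditions: NaHCO3, NaI (cat.), DMF, 40 °C, excess of 1
Reagents that add atoms: none
Why: Williamson etherification; with a weak base only the more acidic 4-OH (para to the formyl group) is ionised, so the benzyl group goes on the oxygen that will carry the aryl-bearing carbon of ring E.

**Step 5**
Reactants: 6 (R)-4-benzyloxazolidin-2-one
Product: 8 (R)-4-benzyl-3-(bromoacetyl)oxazolidin-2-one, via N-lithio oxazolidinone 7 (not isolated)
Conditions: n-BuLi, THF, −78 °C; then BrCH2COBr, −78 °C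
Reagents that add atoms: bromoacetyl bromide, O=C(Br)CBr
Why: N-acylation of the lithiated oxazolidinone by the acid bromide; the stereocenter of the auxiliary is not touched.

**Step 6**
Reactants: 5 4-{[3,4-bis(triisopropylsilyloxy)phenyl]methoxy}-3-hydroxybenzaldehyde; 8 (R)-4-benzyl-3-(bromoacetyl)oxazolidin-2-one
Product: 9 (R)-4-benzyl-3-{[2-({3,4-bis(triisopropylsilyloxy)phenyl}methoxy)-5-formylphenoxy]acetyl}oxazolidin-2-one
Conditions: K2CO3, MeCN, rt
Reagents that add atoms: none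
Why: Williamson etherification of the remaining phenol by SN2 displacement on the highly reactive alpha-bromo imide.

**Step 7**
Reactants: 9 (R)-4-benzyl-3-{[2-({3,4-bis(triisopropylsilyloxy)phenyl}methoxy)-5-formylphenoxy]acetyl}oxazolidin-2-one
Product: 12 (R)-4-benzyl-3-{[(2S,3R)-3-[3,4-bis(triisopropylsilyloxy)phenyl]-7-formyl-2,3-dihydro-1,4-benzodioxin-2-yl]carbonyl}oxazolidin-2-one (trans), via benzylic cation DDQH salt 10 (not isolated), via titanium enolate of the cation 11 (not isolated)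
Conditions: DDQ (1.05 equiv), 4 Å molecular sieves, CH2Cl2 (0.01 M), 0 °C to rt; then −78 °C, TiCl4 (3 equiv), then i-Pr2NEt (3.5 equiv), −78 to −20 °C; aq. NH4Cl
Reagents that add atoms: none
Why: Proposed new method: DDQ abstracts hydride from the only C–H that is both benzylic to the electron-rich bis(silyloxy)aryl ring C and alpha to an ether oxygen, and the resulting aryloxy-substituted benzylic cation (held as its DDQH adduct, or as the alpha-chloro ether once TiCl4 is added) is captured at the alpha-carbon of the chelated (Z)-titanium enolate that TiCl4/i-Pr2NEt then generate from the tethered imide, which forges the bond between the two O–CH carbons. The closest known reaction types are the DDQ-mediated oxidative cyclisation of benzylic ethers onto tethered enol nucleophiles and the SN1-type alkylation of titanium enolates of N-acyloxazolidinones by alpha-chloro ethers or acetals; their union in one flask and the closure of a 1,4-benzodioxane through its C2–C3 bond are new. Ring E closes in a 6-(enolexo)-endo-trig mode, the enolate C=C lying outside and the C=O+ of the oxocarbenium inside the new ring. The acyl-bearing carbon is set by the (R)-4-benzyl auxiliary, whose benzyl group shields one face of the chelated enolate so that the cation adds to the other (S in the imide, the same spatial arrangement being R in the target after reduction), and the aryl-bearing carbon is set by a chair-like transition state that keeps ring C pseudo-equatorial and trans to the bulky chelated imide. The step needs site-selective hydride abstraction, which the formyl group secures by deactivating ring B while the glycolyl CH2 is not hydridic, and intramolecular C-alkylation in preference to intermolecular aldol addition to the formyl group, which the tether, the pre-formed cation and high dilution secure.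

**Step 8**
Reactants: 13 (S)-4-benzyloxazolidin-2-one
Product: 15 (S)-4-benzyl-3-(bromoacetyl)oxazolidin-2-one, via N-lithio oxazolidinone 14 (not isolated)
Conditions: n-BuLi, THF, −78 °C; then BrCH2COBr, −78 °C
Reagents that add atoms: bromoacetyl bromide, O=C(Br)CBr
Why: Same N-acylation as step 5, in the enantiomeric series needed for ring D.

**Step 9**
Reactants: 16 3-bromo-4-hydroxybenzaldehyde
Product: 17 ethyl (E)-3-(3-bromo-4-hydroxyphenyl)prop-2-enoate
Conditions: Ph3P=CHCO2Et (1.3 equiv), toluene, 80 °C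
Reagents that add atoms: ethyl (triphenylphosphoranylidene)acetate, CCOC(=O)C=P(c1ccccc1)(c1ccccc1)c1ccccc1
Why: Wittig reaction with a stabilised ylide gives the (E)-enoate that later becomes the propenol side chain.

**Step 10**
Reactants: 17 ethyl (E)-3-(3-bromo-4-hydroxyphenyl)prop-2-enoate; 15 (S)-4-benzyl-3-(bromoacetyl)oxazolidin-2-one
Product: 18 (S)-4-benzyl-3-({2-bromo-4-[(E)-3-ethoxy-3-oxoprop-1-enyl]phenoxy}acetyl)oxazolidin-2-one
Conditions: K2CO3, MeCN, rt
Reagents that add atoms: none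
Why: Williamson etherification (SN2) places the glycolyl unit on the oxygen para to the side chain and leaves the ortho bromide for the later C–O coupling.

**Step 11**
Reactants: 18 (S)-4-benzyl-3-({2-bromo-4-[(E)-3-ethoxy-3-oxoprop-1-enyl]phenoxy}acetyl)oxazolidin-2-one; 12 (R)-4-benzyl-3-{[(2S,3R)-3-[3,4-bis(triisopropylsilyloxy)phenyl]-7-formyl-2,3-dihydro-1,4-benzodioxin-2-yl]carbonyl}oxazolidin-2-one
Product: 20 (S)-4-benzyl-3-[(2S,3R)-2-{2-bromo-4-[(E)-3-ethoxy-3-oxoprop-1-enyl]phenoxy}-3-hydroxy-3-{(2R,3S)-2-[3,4-bis(triisopropylsilyloxy)phenyl]-3-[(R)-4-benzyl-2-oxooxazolidine-3-carbonyl]-2,3-dihydro-1,4-benzodioxin-6-yl}propanoyl]oxazolidin-2-one (syn aldol adduct), via dibutylboron (Z)-enolate 19 (not isolated)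
Conditions: 18 (1.2 equiv), Bu2BOTf, i-Pr2NEt, CH2Cl2, −78 to 0 °C; then 12, −78 to 0 °C; pH 7 buffer, MeOH, H2O2, 0 °C
Reagents that add atoms: none
Why: Evans syn-aldol reaction: the (Z)-boron enolate reacts through a Zimmerman–Traxler chair and the (S)-benzyl auxiliary (dipole-opposed, non-chelated) selects the enolate face, which should give the (2S,3R)-syn adduct.

**Step 12**
Reactants: 20 syn aldol adduct carrying both auxiliaries
Product: 21 ethyl (E)-3-[3-bromo-4-({(1R,2R)-1-{(2R,3R)-2-[3,4-bis(triisopropylsilyloxy)phenyl]-3-(hydroxymethyl)-2,3-dihydro-1,4-benzodioxin-6-yl}-1,3-dihydroxypropan-2-yl}oxy)phenyl]prop-2-enoate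
Conditions: NaBH4 (excess), THF/H2O 4:1, 0 °C to rt
Reagents that add atoms: none
Why: Borohydride reductive cleavage of both N-acyloxazolidinones to primary alcohols in aqueous THF, conditions under which the enoate ester is inert and no stereocenter is touched.

**Step 13**
Reactants: 21 triol
Product: 22 ethyl (E)-3-[3-bromo-4-({(1R,2R)-1-{(2R,3R)-2-[3,4-bis(triisopropylsilyloxy)phenyl]-3-[(tert-butyldimethylsilyloxy)methyl]-2,3-dihydro-1,4-benzodioxin-6-yl}-3-(tert-butyldimethylsilyloxy)-1-hydroxypropan-2-yl}oxy)phenyl]prop-2-enoate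
Conditions: TBSCl (2.3 equiv), imidazole, CH2Cl2, 0 °C
Reagents that add atoms: tert-butyldimethylsilyl chloride, CC(C)(C)[Si](C)(C)Cl
Why: Selective silylation of the two primary hydroxyls over the hindered secondary benzylic one, which must stay free for ring closure.

**Step 14**
Reactants: 22 bis-TBS ether with free benzylic hydroxyl and ortho aryl bromide
Product: 23 ethyl (E)-3-[(2R,3R)-3-{(2R,3R)-2-[3,4-bis(triisopropylsilyloxy)phenyl]-3-[(tert-butyldimethylsilyloxy)methyl]-2,3-dihydro-1,4-benzodioxin-6-yl}-2-[(tert-butyldimethylsilyloxy)methyl]-2,3-dihydro-1,4-benzodioxin-6-yl]prop-2-enoate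
Conditions: Pd(OAc)2 (5 mol %), 2-(di-tert-butylphosphino)-1,1'-binaphthyl (6 mol %), Cs2CO3, toluene, 70 °C
Reagents that add atoms: none
Why: Intramolecular Buchwald–Hartwig-type etherification closes ring D as a six-membered ring at the aryl carbon with retention at the carbinol carbon, so the syn aldol relationship becomes the trans ring.

**Step 15**
Reactants: 23 bis-benzodioxane enoate
Product: 24 (E)-3-[(2R,3R)-3-{(2R,3R)-2-[3,4-bis(triisopropylsilyloxy)phenyl]-3-[(tert-butyldimethylsilyloxy)methyl]-2,3-dihydro-1,4-benzodioxin-6-yl}-2-[(tert-butyldimethylsilyloxy)methyl]-2,3-dihydro-1,4-benzodioxin-6-yl]prop-2-en-1-ol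
Conditions: i-Bu2AlH (3 equiv), CH2Cl2, −78 °C; aq. KNaC4H4O6
Reagents that add atoms: none
Why: 1,2-Reduction of the enoate by the aluminium hydride gives the (E)-allylic alcohol without touching the silyl ethers or the benzylic ethers.

**Step 16**
Reactants: 24 tetrasilylated allylic alcohol
Product: 25 (E)-3-[(2R,3R)-3-[(2R,3R)-2-(3,4-dihydroxyphenyl)-3-(hydroxymethyl)-2,3-dihydro-1,4-benzodioxin-6-yl]-2-(hydroxymethyl)-2,3-dihydro-1,4-benzodioxin-6-yl]prop-2-en-1-ol (target)
Conditions: Bu4NF (6 equiv), AcOH (6 equiv), THF, 0 °C to rt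
Reagents that add atoms: none
Why: Fluoride-mediated global desilylation, buffered with acetic acid so that the para-phenol of ring C stays protonated and quinone methide fragmentation of the benzylic aryl ether is avoided.

**Compound list**

1 | 3,4-dihydroxybenzaldehyde | O=Cc1ccc(O)c(O)c1 | starting material
2 | 3,4-bis(triisopropylsilyloxy)benzaldehyde | O=Cc1ccc(O[Si](C(C)C)(C(C)C)C(C)C)c(O[Si](C(C)C)(C(C)C)C(C)C)c1 | intermediate
3 | [3,4-bis(triisopropylsilyloxy)phenyl]methanol | OCc1ccc(O[Si](C(C)C)(C(C)C)C(C)C)c(O[Si](C(C)C)(C(C)C)C(C)C)c1 | intermediate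
4 | 4-(bromomethyl)-1,2-bis(triisopropylsilyloxy)benzene | BrCc1ccc(O[Si](C(C)C)(C(C)C)C(C)C)c(O[Si](C(C)C)(C(C)C)C(C)C)c1 | intermediate
5 | 4-{[3,4-bis(triisopropylsilyloxy)phenyl]methoxy}-3-hydroxybenzaldehyde | O=Cc1ccc(OCc2ccc(O[Si](C(C)C)(C(C)C)C(C)C)c(O[Si](C(C)C)(C(C)C)C(C)C)c2)c(O)c1 | intermediate
6 | (R)-4-benzyloxazolidin-2-one | O=C1N[C@H](Cc2ccccc2)CO1 | starting material
7 | N-lithio (R)-4-benzyloxazolidin-2-one | O=C1N([Li])[C@H](Cc2ccccc2)CO1 | intermediate (not isolated)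
8 | (R)-4-benzyl-3-(bromoacetyl)oxazolidin-2-one | O=C(CBr)N1C(=O)OC[C@H]1Cc1ccccc1 | intermediate
9 | (R)-4-benzyl-3-{[2-({3,4-bis(triisopropylsilyloxy)phenyl}methoxy)-5-formylphenoxy]acetyl}oxazolidin-2-one | O=Cc1ccc(OCc2ccc(O[Si](C(C)C)(C(C)C)C(C)C)c(O[Si](C(C)C)(C(C)C)C(C)C)c2)c(OCC(=O)N2C(=O)OC[C@H]2Cc2ccccc2)c1 | intermediate
10 | aryloxy benzylic cation of 9 as its DDQH salt (ion pair or covalent adduct) | O=Cc1ccc(O[CH+]c2ccc(O[Si](C(C)C)(C(C)C)C(C)C)c(O[Si](C(C)C)(C(C)C)C(C)C)c2)c(OCC(=O)N2C(=O)OC[C@H]2Cc2ccccc2)c1.[O-]c1c(Cl)c(Cl)c(O)c(C#N)c1C#N | intermediate (not isolated)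
11 | trichlorotitanium (Z)-enolate of the cation | O=Cc1ccc(O[CH+]c2ccc(O[Si](C(C)C)(C(C)C)C(C)C)c(O[Si](C(C)C)(C(C)C)C(C)C)c2)c(O/C=C(\O[Ti](Cl)(Cl)Cl)N2C(=O)OC[C@H]2Cc2ccccc2)c1.[O-]c1c(Cl)c(Cl)c(O)c(C#N)c1C#N | intermediate (not isolated)
12 | (R)-4-benzyl-3-{[(2S,3R)-3-[3,4-bis(triisopropylsilyloxy)phenyl]-7-formyl-2,3-dihydro-1,4-benzodioxin-2-yl]carbonyl}oxazolidin-2-one (trans) | O=Cc1ccc2c(c1)O[C@H](C(=O)N1C(=O)OC[C@H]1Cc1ccccc1)[C@@H](c1ccc(O[Si](C(C)C)(C(C)C)C(C)C)c(O[Si](C(C)C)(C(C)C)C(C)C)c1)O2 | intermediate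
13 | (S)-4-benzyloxazolidin-2-one | O=C1N[C@@H](Cc2ccccc2)CO1 | starting material
14 | N-lithio (S)-4-benzyloxazolidin-2-one | O=C1N([Li])[C@@H](Cc2ccccc2)CO1 | intermediate (not isolated)
15 | (S)-4-benzyl-3-(bromoacetyl)oxazolidin-2-one | O=C(CBr)N1C(=O)OC[C@@H]1Cc1ccccc1 | intermediate
16 | 3-bromo-4-hydroxybenzaldehyde | O=Cc1ccc(O)c(Br)c1 | starting material
17 | ethyl (E)-3-(3-bromo-4-hydroxyphenyl)prop-2-enoate | CCOC(=O)/C=C/c1ccc(O)c(Br)c1 | intermediate
18 | (S)-4-benzyl-3-({2-bromo-4-[(E)-3-ethoxy-3-oxoprop-1-enyl]phenoxy}acetyl)oxazolidin-2-one | CCOC(=O)/C=C/c1ccc(OCC(=O)N2C(=O)OC[C@@H]2Cc2ccccc2)c(Br)c1 | intermediate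
19 | dibutylboron (Z)-enolate of 18 | CCOC(=O)/C=C/c1ccc(O/C=C(\OB(CCCC)CCCC)N2C(=O)OC[C@@H]2Cc2ccccc2)c(Br)c1 | intermediate (not isolated)
20 | syn aldol adduct, (2S,3R) at the new propanoyl carbons, both auxiliaries in place | CCOC(=O)/C=C/c1ccc(O[C@H](C(=O)N2C(=O)OC[C@@H]2Cc2ccccc2)[C@H](O)c2ccc3c(c2)O[C@H](C(=O)N2C(=O)OC[C@H]2Cc2ccccc2)[C@@H](c2ccc(O[Si](C(C)C)(C(C)C)C(C)C)c(O[Si](C(C)C)(C(C)C)C(C)C)c2)O3)c(Br)c1 | intermediate
21 | triol: ethyl (E)-3-[3-bromo-4-({(1R,2R)-1-{(2R,3R)-2-[3,4-bis(triisopropylsilyloxy)phenyl]-3-(hydroxymethyl)-2,3-dihydro-1,4-benzodioxin-6-yl}-1,3-dihydroxypropan-2-yl}oxy)phenyl]prop-2-enoate | CCOC(=O)/C=C/c1ccc(O[C@H](CO)[C@H](O)c2ccc3c(c2)O[C@H](CO)[C@@H](c2ccc(O[Si](C(C)C)(C(C)C)C(C)C)c(O[Si](C(C)C)(C(C)C)C(C)C)c2)O3)c(Br)c1 | intermediate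
22 | bis(tert-butyldimethylsilyl) ether of 21 at both primary hydroxyls | CCOC(=O)/C=C/c1ccc(O[C@H](CO[Si](C)(C)C(C)(C)C)[C@H](O)c2ccc3c(c2)O[C@H](CO[Si](C)(C)C(C)(C)C)[C@@H](c2ccc(O[Si](C(C)C)(C(C)C)C(C)C)c(O[Si](C(C)C)(C(C)C)C(C)C)c2)O3)c(Br)c1 | intermediate
23 | ethyl (E)-3-[(2R,3R)-3-{(2R,3R)-2-[3,4-bis(triisopropylsilyloxy)phenyl]-3-[(tert-butyldimethylsilyloxy)methyl]-2,3-dihydro-1,4-benzodioxin-6-yl}-2-[(tert-butyldimethylsilyloxy)methyl]-2,3-dihydro-1,4-benzodioxin-6-yl]prop-2-enoate | CCOC(=O)/C=C/c1ccc2c(c1)O[C@H](c1ccc3c(c1)O[C@H](CO[Si](C)(C)C(C)(C)C)[C@@H](c1ccc(O[Si](C(C)C)(C(C)C)C(C)C)c(O[Si](C(C)C)(C(C)C)C(C)C)c1)O3)[C@@H](CO[Si](C)(C)C(C)(C)C)O2 | intermediate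
24 | allylic alcohol from 23, all four silyl ethers in place | OC/C=C/c1ccc2c(c1)O[C@H](c1ccc3c(c1)O[C@H](CO[Si](C)(C)C(C)(C)C)[C@@H](c1ccc(O[Si](C(C)C)(C(C)C)C(C)C)c(O[Si](C(C)C)(C(C)C)C(C)C)c1)O3)[C@@H](CO[Si](C)(C)C(C)(C)C)O2 | intermediate
25 | (E)-3-[(2R,3R)-3-[(2R,3R)-2-(3,4-dihydroxyphenyl)-3-(hydroxymethyl)-2,3-dihydro-1,4-benzodioxin-6-yl]-2-(hydroxymethyl)-2,3-dihydro-1,4-benzodioxin-6-yl]prop-2-en-1-ol | OC/C=C/c1ccc2c(c1)O[C@H](c1ccc3c(c1)O[C@H](CO)[C@@H](c1ccc(O)c(O)c1)O3)[C@@H](CO)O2 | target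

**Summary**

Total step count: 16. Longest linear sequence: 12 steps (steps 1, 2, 3, 4, 6, 7, 11, 12, 13, 14, 15, 16).

**Steps most likely to fail**

Step 7 (proposed new method). Hydride abstraction may be sluggish or unselective because the ring B oxygen next to the benzylic carbon is a poor donor. The cation may be lost to intermolecular Friedel–Crafts or aldol pathways before the enolate forms. Facial or trans control in the closure may be poor. The fallback uses known chemistry, closes ring E through its aryl C–O bond, sets out from 15 and 2, and returns at 22. Commercial 4-bromo-3-hydroxybenzonitrile would be alkylated with 15 (K2CO3, MeCN) to the cyanoaryloxyacetyl imide F1. Its dibutylboron enolate would add to aldehyde 2 in an Evans syn-aldol reaction to give the syn adduct F2. NaBH4 in aqueous THF would give the diol F3, and TBSCl/imidazole the primary silyl ether F4. Pd-catalysed intramolecular etherification under the conditions of step 14 (the bromide lies para to the nitrile) would give the benzodioxane nitrile F5. i-Bu2AlH followed by mild aqueous acid would give the benzodioxane aldehyde F6. The aldol reaction of step 11 with 18 would give the mono-auxiliary aldol adduct F7, NaBH4 the diol F8, and silylation of its primary hydroxyl would give 22.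

Step 14. Beta-hydride elimination from the palladium alkoxide of the hindered secondary benzylic alcohol (ketone formation and hydrodebromination) may outpace C–O reductive elimination. The fallback sets out from 22 and returns at 23. Miyaura borylation (B2pin2, PdCl2(dppf), KOAc, dioxane, 80 °C) would give the arylboronate F9, and NaBO3·4H2O oxidation the phenol F10. A catalytic acid (BF3·OEt2, CH2Cl2, −40 °C) would then ionise the para-alkoxybenzylic alcohol, and the phenol would close ring D by an SN1 pathway under thermodynamic control to the trans isomer 23.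

Step 6. Acyl transfer from the imide to the phenoxide (loss of the auxiliary) may compete with SN2 displacement of bromide. The fallback sets out from 5 and returns at 9. Alkylation with allyl bromoacetate (K2CO3, MeCN) would give the allyl ester F11, and Pd(PPh3)4 with morpholine would release the aryloxyacetic acid F12. Activation as the mixed pivalic anhydride (t-BuCOCl, Et3N) and acylation of 6 in the presence of LiCl would give 9.

**Further compounds**

F1 | step 7 | (S)-4-benzyl-3-[(2-bromo-5-cyanophenoxy)acetyl]oxazolidin-2-one | N#Cc1ccc(Br)c(OCC(=O)N2C(=O)OC[C@@H]2Cc2ccccc2)c1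
F2 | step 7 | (S)-4-benzyl-3-[(2S,3R)-3-[3,4-bis(triisopropylsilyloxy)phenyl]-2-(2-bromo-5-cyanophenoxy)-3-hydroxypropanoyl]oxazolidin-2-one | N#Cc1ccc(Br)c(O[C@H](C(=O)N2C(=O)OC[C@@H]2Cc2ccccc2)[C@H](O)c2ccc(O[Si](C(C)C)(C(C)C)C(C)C)c(O[Si](C(C)C)(C(C)C)C(C)C)c2)c1
F3 | step 7 | 4-bromo-3-({(1R,2R)-1-[3,4-bis(triisopropylsilyloxy)phenyl]-1,3-dihydroxypropan-2-yl}oxy)benzonitrile | N#Cc1ccc(Br)c(O[C@H](CO)[C@H](O)c2ccc(O[Si](C(C)C)(C(C)C)C(C)C)c(O[Si](C(C)C)(C(C)C)C(C)C)c2)c1
F4 | step 7 | 4-bromo-3-({(1R,2R)-1-[3,4-bis(triisopropylsilyloxy)phenyl]-3-(tert-butyldimethylsilyloxy)-1-hydroxypropan-2-yl}oxy)benzonitrile | N#Cc1ccc(Br)c(O[C@H](CO[Si](C)(C)C(C)(C)C)[C@H](O)c2ccc(O[Si](C(C)C)(C(C)C)C(C)C)c(O[Si](C(C)C)(C(C)C)C(C)C)c2)c1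
F5 | step 7 | (2R,3R)-2-[3,4-bis(triisopropylsilyloxy)phenyl]-3-[(tert-butyldimethylsilyloxy)methyl]-2,3-dihydro-1,4-benzodioxine-6-carbonitrile | N#Cc1ccc2c(c1)O[C@H](CO[Si](C)(C)C(C)(C)C)[C@@H](c1ccc(O[Si](C(C)C)(C(C)C)C(C)C)c(O[Si](C(C)C)(C(C)C)C(C)C)c1)O2
F6 | step 7 | (2R,3R)-2-[3,4-bis(triisopropylsilyloxy)phenyl]-3-[(tert-butyldimethylsilyloxy)methyl]-2,3-dihydro-1,4-benzodioxine-6-carbaldehyde | O=Cc1ccc2c(c1)O[C@H](CO[Si](C)(C)C(C)(C)C)[C@@H](c1ccc(O[Si](C(C)C)(C(C)C)C(C)C)c(O[Si](C(C)C)(C(C)C)C(C)C)c1)O2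
F7 | step 7 | syn aldol adduct of 18 with F6, (2S,3R) at the new propanoyl carbons, (S)-auxiliary in place | CCOC(=O)/C=C/c1ccc(O[C@H](C(=O)N2C(=O)OC[C@@H]2Cc2ccccc2)[C@H](O)c2ccc3c(c2)O[C@H](CO[Si](C)(C)C(C)(C)C)[C@@H](c2ccc(O[Si](C(C)C)(C(C)C)C(C)C)c(O[Si](C(C)C)(C(C)C)C(C)C)c2)O3)c(Br)c1
F8 | step 7 | diol from F7, (1R,2R), ring E hydroxymethyl silylated | CCOC(=O)/C=C/c1ccc(O[C@H](CO)[C@H](O)c2ccc3c(c2)O[C@H](CO[Si](C)(C)C(C)(C)C)[C@@H](c2ccc(O[Si](C(C)C)(C(C)C)C(C)C)c(O[Si](C(C)C)(C(C)C)C(C)C)c2)O3)c(Br)c1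
F9 | step 14 | pinacol arylboronate in place of the bromide of 22 | CCOC(=O)/C=C/c1ccc(O[C@H](CO[Si](C)(C)C(C)(C)C)[C@H](O)c2ccc3c(c2)O[C@H](CO[Si](C)(C)C(C)(C)C)[C@@H](c2ccc(O[Si](C(C)C)(C(C)C)C(C)C)c(O[Si](C(C)C)(C(C)C)C(C)C)c2)O3)c(B2OC(C)(C)C(C)(C)O2)c1
F10 | step 14 | phenol in place of the bromide of 22 | CCOC(=O)/C=C/c1ccc(O[C@H](CO[Si](C)(C)C(C)(C)C)[C@H](O)c2ccc3c(c2)O[C@H](CO[Si](C)(C)C(C)(C)C)[C@@H](c2ccc(O[Si](C(C)C)(C(C)C)C(C)C)c(O[Si](C(C)C)(C(C)C)C(C)C)c2)O3)c(O)c1
F11 | step 6 | allyl [2-({3,4-bis(triisopropylsilyloxy)phenyl}methoxy)-5-formylphenoxy]acetate | O=Cc1ccc(OCc2ccc(O[Si](C(C)C)(C(C)C)C(C)C)c(O[Si](C(C)C)(C(C)C)C(C)C)c2)c(OCC(=O)OCC=C)c1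
F12 | step 6 | [2-({3,4-bis(triisopropylsilyloxy)phenyl}methoxy)-5-formylphenoxy]acetic acid | O=Cc1ccc(OCc2ccc(O[Si](C(C)C)(C(C)C)C(C)C)c(O[Si](C(C)C)(C(C)C)C(C)C)c2)c(OCC(=O)O)c1
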